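The ten-membered carbocycle (ring locants: C1 carries the aroyl ester, C2 the isopropyl group, C3 the hydroxyl) is disconnected at C2–C3. The key step is a catalytic enantioselective reductive aldol macrocyclisation of an achiral open-chain C15 keto-enal: hydride addition to its isopropylidene ketone creates the isopropyl group and a regiodefined enolate at C2, which closes the ring onto the enal carbon C3 and sets C2 and C3 in one operation. It exploits the C1(O)–C2(iPr)–C3(O) triad as a masked aldol and the two Z ring alkenes, installed beforehand from nerol. C1 is then relayed from C3, and an Evans–Tishchenko reduction finally delivers the C3 carbinol and the ester on O1.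

Key step: step 9

Remark: the SMILES defines both trisubstituted ring alkenes as Z (ring carbons cis) and the triad as 1S,2S,3S; the route is built for this isomer, and the target ring locants C1–C10 (C4=C5 and C8=C9 the alkenes, methyl on C5 and C9) are used for all ring compounds.
Remark: the sense of induction of the chiral catalyst in step 9 cannot be fixed on paper; the catalyst is defined as the enantiomer that gives the (2S,3R)-aldol 17.

Step 1
Reactants: 1 nerol [(2Z)-3,7-dimethylocta-2,6-dien-1-ol]
Product: 2 tert-butyl{[(2Z)-3,7-dimethylocta-2,6-dien-1-yl]oxy}diphenylsilane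
Conditions: TBDPSCl, imidazole, DMF, 0 °C to rt
Reagents that add atoms: tert-butyl(chloro)diphenylsilane (TBDPSCl), CC(C)(C)[Si](Cl)(c1ccccc1)c1ccccc1
Why: Silyl ether formation of the primary allylic alcohol (imidazole-promoted silylation); the TBDPS group should survive the periodic acid, ylide and tert-butyllithium steps that follow.

Step 2
Reactants: 2 tert-butyl{[(2Z)-3,7-dimethylocta-2,6-dien-1-yl]oxy}diphenylsilane
Product: 4 (4Z)-6-[(tert-butyldiphenylsilyl)oxy]-4-methylhex-4-enal, via 6,7-epoxide 3 (not isolated)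
Conditions: mCPBA (1.0 equiv), CH2Cl2, −20 °C; then H5IO6, THF/H2O, 0 °C
Reagents that add atoms: 3-chloroperoxybenzoic acid (mCPBA), O=C(OO)c1cccc(Cl)c1
Why: Prilezhaev epoxidation should take the more electron-rich distal trisubstituted alkene (the proximal one is deactivated by the allylic silyloxy group), and periodic acid hydrolyses the epoxide and cleaves the glycol (Malaprade cleavage) without touching the Z alkene.

Step 3
Reactants: 4 (4Z)-6-[(tert-butyldiphenylsilyl)oxy]-4-methylhex-4-enal; 5 ethyltriphenylphosphonium bromide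
Product: 7 tert-butyl{[(2Z,6Z)-7-iodo-3-methylocta-2,6-dien-1-yl]oxy}diphenylsilane, via iodo-ylide 6 (not isolated)
Conditions: 5, n-BuLi, THF, rt; I2, −78 °C; NaN(SiMe3)2, −20 °C; then 4, −78 °C to rt
Reagents that add atoms: iodine, II
Why: Stork–Zhao-type Wittig olefination with the α-iodo ylide, which as an unstabilised ylide under kinetic control at −78 °C should give the (Z)-iodoalkene (iodine cis to the chain) and thereby fixes the geometry of the later C8=C9 ring alkene.

Step 4
Reactants: 7 tert-butyl{[(2Z,6Z)-7-iodo-3-methylocta-2,6-dien-1-yl]oxy}diphenylsilane; 8 ethylene oxide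
Product: 10 (3Z,7Z)-9-[(tert-butyldiphenylsilyl)oxy]-3,7-dimethylnona-3,7-dien-1-ol, via alkenyllithium 9 (not isolated)
Conditions: t-BuLi (2.1 equiv), Et2O, −78 °C; 8, −78 to 0 °C; H2O
Reagents that add atoms: none
Why: Iodine–lithium exchange occurs with retention of the alkene geometry and the alkenyllithium opens ethylene oxide by SN2 attack, so that the future C10 and C1 are attached cis to the chain.

Step 5
Reactants: 10 (3Z,7Z)-9-[(tert-butyldiphenylsilyl)oxy]-3,7-dimethylnona-3,7-dien-1-ol
Product: 11 (3Z,7Z)-9-[(tert-butyldiphenylsilyl)oxy]-3,7-dimethylnona-3,7-dienal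
Conditions: Dess–Martin periodinane, pyridine, CH2Cl2, 0 °C
Reagents that add atoms: none
Why: Dess–Martin oxidation under buffered, non-basic conditions should give the β,γ-unsaturated aldehyde without migration of the alkene into conjugation, and the crude aldehyde is used at once.

Step 6
Reactants: 11 (3Z,7Z)-9-[(tert-butyldiphenylsilyl)oxy]-3,7-dimethylnona-3,7-dienal; 12 (2-methylprop-1-en-1-yl)magnesium bromide
Product: 13 (6Z,10Z)-12-[(tert-butyldiphenylsilyl)oxy]-2,6,10-trimethyldodeca-2,6,10-trien-4-ol (racemic)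
Conditions: 12 (0.5 M in THF), THF, −78 °C; aq NH4Cl
Reagents that add atoms: none
Why: Grignard 1,2-addition of the alkenylmagnesium reagent, which at −78 °C should outrun enolisation of the aldehyde; the new carbinol centre is formed as a racemate, which is immaterial because it is oxidised in step 8.

Step 7
Reactants: 13 (6Z,10Z)-12-[(tert-butyldiphenylsilyl)oxy]-2,6,10-trimethyldodeca-2,6,10-trien-4-ol
Product: 14 (2Z,6Z)-3,7,11-trimethyldodeca-2,6,10-triene-1,9-diol (racemic)
Conditions: Bu4NF, THF, 0 °C to rt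
Reagents that add atoms: none
Why: Fluoride-induced desilylation frees the primary allylic alcohol and leaves the three alkenes untouched.

Step 8
Reactants: 14 (2Z,6Z)-3,7,11-trimethyldodeca-2,6,10-triene-1,9-diol
Product: 15 (2Z,6Z)-3,7,11-trimethyl-9-oxododeca-2,6,10-trienal
Conditions: activated MnO2 (excess), CH2Cl2, rt
Reagents that add atoms: none
Why: Allylic oxidation with MnO2 should convert both allylic alcohols (the primary one to the Z-enal, the secondary one to the isopropylidene ketone) under neutral conditions that neither isomerise the enal nor move the β,γ-alkene into conjugation.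

Step 9
Reactants: 15 (2Z,6Z)-3,7,11-trimethyl-9-oxododeca-2,6,10-trienal
Product: 17 (2S,3R,4Z,8Z)-3-hydroxy-5,9-dimethyl-2-(propan-2-yl)cyclodeca-4,8-dien-1-one, via trichlorosilyl enolate 16 (not isolated)
Conditions: 15 added by syringe pump to HSiCl3 (3 equiv) and 2,2′-bis(diphenylphosphoryl)-1,1′-binaphthyl (BINAPO, 20 mol%, enantiomer giving (2S,3R)-17), EtCN/CH2Cl2, −78 °C, final 0.005 M; then aq NaHCO3
Reagents that add atoms: none
Why: Proposed new method: the bis(phosphine oxide) activates HSiCl3 as a hypervalent hydridosilicate that transfers hydride to the β-carbon of the s-cis isopropylidene ketone through a six-membered array, which creates the isopropyl group and, regiospecifically at C2, the (Z)-trichlorosilyl enolate 16, and the catalyst-bound enolate then adds to the tethered aldehyde through a closed chair-like transition state. The closest known reaction type is the intermolecular phosphine-oxide-catalysed reductive aldol reaction of enones and aldehydes with HSiCl3, enantioselective with BINAPO, which is extended here to an intramolecular macrocyclisation of an enone-enal. The ten-membered carbocycle closes in the 10-(enolendo)-exo-trig mode by formation of the C2–C3 bond. C3 is set by the chiral BINAPO-silicon complex, the only source of asymmetry for the achiral substrate, which selects the aldehyde face, and C2 follows from the Z enolate geometry in the chair (syn aldol, 2S,3R). The step needs 1,4-reduction of the ketone in preference to the enal, which the s-cis-locked β,β-disubstituted enone against the s-trans enal and the low temperature should secure, and ring closure in preference to oligomerisation, which slow addition at high dilution and the two Z alkenes that fold the chain should secure. The sense of induction has to be established on the first run and the catalyst enantiomer is chosen accordingly.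

Step 10
Reactants: 17 (2S,3R,4Z,8Z)-3-hydroxy-5,9-dimethyl-2-(propan-2-yl)cyclodeca-4,8-dien-1-one
Product: 19 (1S,2R,3R,4Z,8Z)-5,9-dimethyl-2-(propan-2-yl)cyclodeca-4,8-diene-1,3-diol, via diethylboron chelate 18 (not isolated)
Conditions: Et2BOMe, THF/MeOH 4:1, −78 °C; NaBH4; then MeOH co-evaporation
Reagents that add atoms: none
Why: Narasaka–Prasad reduction, in which Et2BOMe ties O3 and the C1 carbonyl into a six-membered boron chelate and external hydride adds axially, so that the C3 carbinol sets C1 in the 1,3-syn sense.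

Step 11
Reactants: 19 (1S,2R,3R,4Z,8Z)-5,9-dimethyl-2-(propan-2-yl)cyclodeca-4,8-diene-1,3-diol
Product: 20 (1S,2R,4Z,8Z)-1-hydroxy-5,9-dimethyl-2-(propan-2-yl)cyclodeca-4,8-dien-3-one
Conditions: activated MnO2, CH2Cl2, rt
Reagents that add atoms: none
Why: Chemoselective MnO2 oxidation of the allylic C3 alcohol beside the non-allylic C1 alcohol should give the β-hydroxy enone under neutral conditions that leave the epimerisable C2 centre untouched.

Step 12
Reactants: 20 (1S,2R,4Z,8Z)-1-hydroxy-5,9-dimethyl-2-(propan-2-yl)cyclodeca-4,8-dien-3-one; 21 4-[(tert-butyldimethylsilyl)oxy]benzaldehyde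
Product: 23 (1S,2S,3S,4Z,8Z)-3-hydroxy-5,9-dimethyl-2-(propan-2-yl)cyclodeca-4,8-dien-1-yl 4-[(tert-butyldimethylsilyl)oxy]benzoate, via samarium-bound hemiacetal 22 (not isolated)
Conditions: SmI2 (30 mol%), 21 (4 equiv), THF, −10 °C
Reagents that add atoms: none
Why: Evans–Tishchenko reduction, in which the trivalent samarium catalyst generated from SmI2 and the aldehyde holds the hemiacetal on O1 and the C3 carbonyl in a chair-like array and intramolecular hydride transfer sets C3 1,3-anti to C1 (control by C1) while O1 becomes the aryl ester.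

Step 13
Reactants: 23 (1S,2S,3S,4Z,8Z)-3-hydroxy-5,9-dimethyl-2-(propan-2-yl)cyclodeca-4,8-dien-1-yl 4-[(tert-butyldimethylsilyl)oxy]benzoate
Product: 24 (1S,2S,3S,4Z,8Z)-3-hydroxy-5,9-dimethyl-2-(propan-2-yl)cyclodeca-4,8-dien-1-yl 4-hydroxybenzoate (CNP0249141.6)
Conditions: Bu4NF, AcOH, THF, 0 °C
Reagents that add atoms: none
Why: Fluoride-mediated cleavage of the aryl silyl ether (desilylation), buffered with acetic acid so that the ester does not migrate and the allylic alcohol is not affected.

Compound list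
1 | nerol, (2Z)-3,7-dimethylocta-2,6-dien-1-ol | CC(C)=CCC/C(C)=C\CO | starting material
2 | tert-butyl{[(2Z)-3,7-dimethylocta-2,6-dien-1-yl]oxy}diphenylsilane | CC(C)=CCC/C(C)=C\CO[Si](c1ccccc1)(c1ccccc1)C(C)(C)C | intermediate
3 | tert-butyl{[(2Z)-5-(3,3-dimethyloxiran-2-yl)-3-methylpent-2-en-1-yl]oxy}diphenylsilane (racemic 6,7-epoxide, not isolated) | CC1(C)OC1CC/C(C)=C\CO[Si](c1ccccc1)(c1ccccc1)C(C)(C)C | intermediate
4 | (4Z)-6-[(tert-butyldiphenylsilyl)oxy]-4-methylhex-4-enal | O=CCC/C(C)=C\CO[Si](c1ccccc1)(c1ccccc1)C(C)(C)C | intermediate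
5 | ethyltriphenylphosphonium bromide | CC[P+](c1ccccc1)(c1ccccc1)c1ccccc1.[Br-] | starting material
6 | (1-iodoethylidene)triphenylphosphorane (iodo-ylide, not isolated) | CC(I)=P(c1ccccc1)(c1ccccc1)c1ccccc1 | intermediate
7 | tert-butyl{[(2Z,6Z)-7-iodo-3-methylocta-2,6-dien-1-yl]oxy}diphenylsilane | C/C(I)=C/CC/C(C)=C\CO[Si](c1ccccc1)(c1ccccc1)C(C)(C)C | intermediate
8 | ethylene oxide (oxirane) | C1CO1 | starting material
9 | {(2E,6Z)-8-[(tert-butyldiphenylsilyl)oxy]-6-methylocta-2,6-dien-2-yl}lithium (alkenyllithium with lithium cis to the chain, not isolated) | C/C([Li])=C/CC/C(C)=C\CO[Si](c1ccccc1)(c1ccccc1)C(C)(C)C | intermediate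
10 | (3Z,7Z)-9-[(tert-butyldiphenylsilyl)oxy]-3,7-dimethylnona-3,7-dien-1-ol | OCC/C(C)=C\CC/C(C)=C\CO[Si](c1ccccc1)(c1ccccc1)C(C)(C)C | intermediate
11 | (3Z,7Z)-9-[(tert-butyldiphenylsilyl)oxy]-3,7-dimethylnona-3,7-dienal | O=CC/C(C)=C\CC/C(C)=C\CO[Si](c1ccccc1)(c1ccccc1)C(C)(C)C | intermediate
12 | (2-methylprop-1-en-1-yl)magnesium bromide | CC(C)=C[Mg]Br | starting material
13 | (6Z,10Z)-12-[(tert-butyldiphenylsilyl)oxy]-2,6,10-trimethyldodeca-2,6,10-trien-4-ol (racemic) | CC(C)=CC(O)C/C(C)=C\CC/C(C)=C\CO[Si](c1ccccc1)(c1ccccc1)C(C)(C)C | intermediate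
14 | (2Z,6Z)-3,7,11-trimethyldodeca-2,6,10-triene-1,9-diol (racemic) | CC(C)=CC(O)C/C(C)=C\CC/C(C)=C\CO | intermediate
15 | (2Z,6Z)-3,7,11-trimethyl-9-oxododeca-2,6,10-trienal | CC(C)=CC(=O)C/C(C)=C\CC/C(C)=C\C=O | intermediate
16 | (2Z,6Z,9Z)-3,7,11-trimethyl-9-[(trichlorosilyl)oxy]dodeca-2,6,9-trienal (not isolated) | CC(C)/C=C(\O[Si](Cl)(Cl)Cl)C/C(C)=C\CC/C(C)=C\C=O | intermediate
17 | (2S,3R,4Z,8Z)-3-hydroxy-5,9-dimethyl-2-(propan-2-yl)cyclodeca-4,8-dien-1-one | C/C1=C/[C@@H](O)[C@H](C(C)C)C(=O)C/C(C)=C\CC1 | intermediate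
18 | (2S,3R,4Z,8Z)-3-[(diethylboranyl)oxy]-5,9-dimethyl-2-(propan-2-yl)cyclodeca-4,8-dien-1-one (boron chelate, not isolated) | C/C1=C/[C@@H](OB(CC)CC)[C@H](C(C)C)C(=O)C/C(C)=C\CC1 | intermediate
19 | (1S,2R,3R,4Z,8Z)-5,9-dimethyl-2-(propan-2-yl)cyclodeca-4,8-diene-1,3-diol | C/C1=C/[C@@H](O)[C@H](C(C)C)[C@@H](O)C/C(C)=C\CC1 | intermediate
20 | (1S,2R,4Z,8Z)-1-hydroxy-5,9-dimethyl-2-(propan-2-yl)cyclodeca-4,8-dien-3-one | C/C1=C/C(=O)[C@H](C(C)C)[C@@H](O)C/C(C)=C\CC1 | intermediate
21 | 4-[(tert-butyldimethylsilyl)oxy]benzaldehyde | O=Cc1ccc(O[Si](C)(C)C(C)(C)C)cc1 | starting material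
22 | hemiacetal of 20 (through O1) and 21, bound to samarium as its alkoxide and drawn in neutral form (not isolated) | C/C1=C/C(=O)[C@H](C(C)C)[C@@H](OC(O)c2ccc(O[Si](C)(C)C(C)(C)C)cc2)C/C(C)=C\CC1 | intermediate
23 | (1S,2S,3S,4Z,8Z)-3-hydroxy-5,9-dimethyl-2-(propan-2-yl)cyclodeca-4,8-dien-1-yl 4-[(tert-butyldimethylsilyl)oxy]benzoate | C/C1=C/[C@H](O)[C@H](C(C)C)[C@@H](OC(=O)c2ccc(O[Si](C)(C)C(C)(C)C)cc2)C/C(C)=C\CC1 | intermediate
24 | (1S,2S,3S,4Z,8Z)-3-hydroxy-5,9-dimethyl-2-(propan-2-yl)cyclodeca-4,8-dien-1-yl 4-hydroxybenzoate | C/C1=C/[C@H](O)[C@H](C(C)C)[C@@H](OC(=O)c2ccc(O)cc2)C/C(C)=C\CC1 | target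

Total step count: 13. Longest linear sequence: 13 steps (from nerol).

Steps most likely to fail

1. Step 9 (Proposed new method). What may go wrong: hydride delivery to the aldehyde or the enal instead of the enone, intermolecular aldol oligomerisation, or weak enantiofacial discrimination in the ring-closing transition state. The fallback uses known chemistry, sets out from 13 and comes back at 17. MnO2 oxidation of 13 should give the silyl-protected isopropylidene ketone F1. 1,4-Hydrosilylation (Et3SiH, RhCl(PPh3)3 cat.) gives the triethylsilyl enol ether F2, and NBS at −78 °C the α-bromo ketone F3. HF·pyridine frees the allylic alcohol F4, and MnO2 gives the bromo keto-enal F5. SmI2 (2.2 equiv, THF, −78 °C, high dilution) then forms the same C2–C3 bond by an intramolecular Reformatsky-type aldol reaction of the regiodefined samarium enolate, a known way to close medium rings. It should give the racemic syn aldol F6, which is resolved by preparative chromatography on a chiral stationary phase to return 17.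

2. Step 10. What may go wrong: loss of facial selectivity in the hydride addition if the medium ring distorts the boron chelate (or if step 9 delivers the C3 epimer), and retro-aldol opening of the ring under the borohydride conditions. The fallback sets out from 17 and comes back at 19. Silylation (Et3SiOTf, 2,6-lutidine, −78 °C) gives the triethylsilyl ether F7. Corey–Bakshi–Shibata reduction with (R)-1-methyl-3,3-diphenyltetrahydro-1H,3H-pyrrolo[1,2-c][1,3,2]oxazaborole ((R)-Me-CBS) and catecholborane at −78 °C sets C1 under reagent control (C2 as the large, C10 as the small substituent) and gives the alcohol F8. PPTS in MeOH removes the silyl group and returns 19.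

3. Step 12. What may go wrong: slow hydride transfer in the hindered hemiacetal and competing retro-aldol fragmentation of the β-hydroxy enone, so that conversion stays low. The fallback sets out from 20 and comes back at 23. Steglich esterification of 20 with 4-[(tert-butyldimethylsilyl)oxy]benzoic acid (EDC·HCl, DMAP, CH2Cl2, 0 °C) gives the β-aroyloxy enone F9. Corey–Bakshi–Shibata 1,2-reduction of the enone carbonyl ((S)-Me-CBS, catecholborane, −78 °C, the alkenyl side as the large substituent) sets C3 under reagent control and gives 23.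

Further compounds
F1 | step 9 | (6Z,10Z)-12-[(tert-butyldiphenylsilyl)oxy]-2,6,10-trimethyldodeca-2,6,10-trien-4-one | CC(C)=CC(=O)C/C(C)=C\CC/C(C)=C\CO[Si](c1ccccc1)(c1ccccc1)C(C)(C)C
F2 | step 9 | tert-butyl{[(2Z,6Z,9Z)-3,7,11-trimethyl-9-[(triethylsilyl)oxy]dodeca-2,6,9-trien-1-yl]oxy}diphenylsilane | CC(C)/C=C(\O[Si](CC)(CC)CC)C/C(C)=C\CC/C(C)=C\CO[Si](c1ccccc1)(c1ccccc1)C(C)(C)C
F3 | step 9 | (6Z,10Z)-3-bromo-12-[(tert-butyldiphenylsilyl)oxy]-2,6,10-trimethyldodeca-6,10-dien-4-one (racemic) | CC(C)C(Br)C(=O)C/C(C)=C\CC/C(C)=C\CO[Si](c1ccccc1)(c1ccccc1)C(C)(C)C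
F4 | step 9 | (6Z,10Z)-3-bromo-12-hydroxy-2,6,10-trimethyldodeca-6,10-dien-4-one (racemic) | CC(C)C(Br)C(=O)C/C(C)=C\CC/C(C)=C\CO
F5 | step 9 | (2Z,6Z)-10-bromo-3,7,11-trimethyl-9-oxododeca-2,6-dienal (racemic) | CC(C)C(Br)C(=O)C/C(C)=C\CC/C(C)=C\C=O
F6 | step 9 | racemic syn aldol, 17 together with its enantiomer | C/C1=C/[C@@H](O)[C@H](C(C)C)C(=O)C/C(C)=C\CC1.C/C1=C/[C@H](O)[C@@H](C(C)C)C(=O)C/C(C)=C\CC1
F7 | step 10 | (2S,3R,4Z,8Z)-5,9-dimethyl-2-(propan-2-yl)-3-[(triethylsilyl)oxy]cyclodeca-4,8-dien-1-one | C/C1=C/[C@@H](O[Si](CC)(CC)CC)[C@H](C(C)C)C(=O)C/C(C)=C\CC1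
F8 | step 10 | (1S,2R,3R,4Z,8Z)-5,9-dimethyl-2-(propan-2-yl)-3-[(triethylsilyl)oxy]cyclodeca-4,8-dien-1-ol | C/C1=C/[C@@H](O[Si](CC)(CC)CC)[C@H](C(C)C)[C@@H](O)C/C(C)=C\CC1
F9 | step 12 | (1S,2R,4Z,8Z)-5,9-dimethyl-3-oxo-2-(propan-2-yl)cyclodeca-4,8-dien-1-yl 4-[(tert-butyldimethylsilyl)oxy]benzoate | C/C1=C/C(=O)[C@H](C(C)C)[C@@H](OC(=O)c2ccc(O[Si](C)(C)C(C)(C)C)cc2)C/C(C)=C\CC1
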